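**Retrosynthetic overview**

1. Myrtucommulone A 18 (both arm carbons R) is released in one BCl3 step from the fully O-capped hexasubstituted arene 17 (2-OMe, 4,6-OSiMe3, syncarpyl enols as methyl ethers).
2. Ring A of 17 is cut into a 4,6-bis(silyloxy)-2-pyranone 11 (gives C3–C4–C5–C6) and the methoxy ynone 15 (gives acyl-bearing C1 and C2–O); Diels–Alder addition forms C2–C3 and C1–C6, then CO2 leaves. The feature used: ring A has oxygen on C2, C4 and C6, and its C3–C4–C5 segment with the two identical (R)-CH(iPr)-syncarpyl arms is C2-symmetric, so it is an enolised 2,4-disubstituted 3-oxoglutaric anhydride in disguise.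
3. Pyranone 11 comes from anhydride 10 and keto diester 8, made by a twofold catalytic asymmetric Michael addition of dibenzyl 3-oxoglutarate 5 to isobutylidenesyncarpic acid 4 (sets both stereocentres) with immediate O-methyl capping; 4 comes from syncarpic acid 1 and isobutyraldehyde 2.
4. Ring order: the two syncarpyl rings are bought with 1; the pyranone ring is closed in step 3; ring A is closed in step 6.
5. Two design points: a methyl ynol ether, which has no β-hydrogen and so cannot fragment by retro-ene at the cycloaddition temperature; and methyl-capped syncarpyl enols, which cannot leave in a retro-Michael reaction, cannot close onto the C3 ketone (hemiketal, 4H-pyran) and cannot form an enol lactone with an activated carboxyl.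

Key step: step 6

Assumption: the route is written for whichever pseudo-enantiomer of the squaramide sends the nucleophile to the Si face of the alkylidene CH of 4 (giving R); the sense has to be confirmed on the first adduct.

Remark: the arm carbons keep one and the same spatial arrangement from 6 to 18. They are called R in 6–9, 17 and 18 and S in 10, 11 and 16 only because the pyranone or bridgehead carbon outranks the cyclohexenyl carbon in the CIP ranking there.

**Route**

Step 1
Reactants: 1 syncarpic acid; 2 isobutyraldehyde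
Product: 4 2,2,4,4-tetramethyl-6-(2-methylpropylidene)cyclohexane-1,3,5-trione (isobutylidenesyncarpic acid), via Mannich base 3 (not isolated)
Conditions: piperidine (1.1 equiv), CH2Cl2, 23 °C; then 1 M aq. HCl, 0 °C
Reagents that add atoms: none
Why: Mannich condensation of the acidic trione with the aldehyde and piperidine, followed by acid-induced loss of the amine (a stepwise Knoevenagel condensation), releases the alkylidene only after all trione is consumed, so no second trione can add; no stereocentre is formed.

Step 2
Reactants: 4 isobutylidenesyncarpic acid (2.2 equiv); 5 dibenzyl 3-oxopentanedioate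
Product: 8 dibenzyl 2,4-bis[(1R)-1-(2-methoxy-3,3,5,5-tetramethyl-4,6-dioxocyclohex-1-en-1-yl)-2-methylpropyl]-3-oxopentanedioate (C2/C4 epimers), via mono-adduct 6 (not isolated), via uncapped bis-adduct 7 (not isolated)
Conditions: squaramide from 9-amino-9-deoxy-epi-quinidine or -epi-quinine and 3,5-bis(trifluoromethyl)aniline (10 mol %, one pseudo-enantiomer, chosen for the required face), toluene, −20 °C; then MeOH, TMSCHN2 (2.4 equiv), 0 °C; chromatography
Reagents that add atoms: trimethylsilyldiazomethane, C[Si](C)(C)C=[N+]=[N-]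
Why: Bifunctional organocatalytic Michael addition, in which the squaramide N–H bonds hold a trione carbonyl of 4 while the ammonium-bound enolate of 5 attacks the Si face of the alkylidene CH (ring carbon > isopropyl > H) to set R; the second addition at the remaining CH2 is again catalyst-controlled, so a wrong-face event ends mainly in the meso diastereomer, the epimerisable C2/C4 centres are erased in step 3, and diazo O-methylation of the two strongly acidic enols (the keto ester enol is far less acidic) locks the configuration and removes the free enol OH.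

Step 3
Reactants: 8 capped keto diester
Product: 10 4,6-dihydroxy-3,5-bis[(1S)-1-(2-methoxy-3,3,5,5-tetramethyl-4,6-dioxocyclohex-1-en-1-yl)-2-methylpropyl]-2H-pyran-2-one (enolised cyclic anhydride, drawn as the dienol), via keto diacid 9 (not isolated)
Conditions: H2 (1 atm), Pd/C (10 wt % palladium on carbon), EtOAc, 0 °C; filter, concentrate below 10 °C; Ac2O–AcOH (1:1), 10 °C; evaporate under high vacuum
Reagents that add atoms: none
Why: Hydrogenolysis frees the β-keto diacid under neutral conditions, and cold cyclodehydration with acetic anhydride, the way 3-oxoglutaric acid itself gives its anhydride, closes the six-membered anhydride, which enolises to the hydroxypyranone; the second carboxyl is the only O-nucleophile within reach of the mixed anhydride, and the arm stereocentres are not touched.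

Step 4
Reactants: 10 enolised anhydride
Product: 11 3,5-bis[(1S)-1-(2-methoxy-3,3,5,5-tetramethyl-4,6-dioxocyclohex-1-en-1-yl)-2-methylpropyl]-4,6-bis(trimethylsilyloxy)-2H-pyran-2-one
Conditions: BSA (4 equiv), toluene, 23 → 50 °C; used as the toluene solution without chromatography
Reagents that add atoms: N,O-bis(trimethylsilyl)acetamide, CC(=N[Si](C)(C)C)O[Si](C)(C)C
Why: Neutral O-silylation of the two acidic enol hydroxyls gives the 2-pyranone as a cyclic 1,1,3-trioxygenated diene (a silyl ketene acetal of the anhydride); no stereocentre changes.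

Step 5
Reactants: 12 2-chloro-1,1-dimethoxyethane; 13 N-methoxy-N,2-dimethylpropanamide
Product: 15 1-methoxy-4-methylpent-1-yn-3-one, via lithium methoxyacetylide 14 (not isolated)
Conditions: LiNEt2 (3.1 equiv, from Et2NH and n-BuLi), THF, 0 °C; then 13, −78 → −20 °C; inverse quench into cold aq. NaH2PO4 (pH 4–5)
Reagents that add atoms: none
Why: Threefold base treatment of the chloroacetal (loss of methanol, loss of HCl, deprotonation) gives the lithium alkoxyacetylide, and its acylation by the Weinreb amide stops at the ketone because the tetrahedral chelate survives until the buffered quench, which also protonates diethylamine before it can add to the ynone.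

Step 6
Reactants: 11 bis(silyloxy)pyranone; 15 1-methoxy-4-methylpent-1-yn-3-one (3 equiv)
Product: 17 1-{2-methoxy-3,5-bis[(1R)-1-(2-methoxy-3,3,5,5-tetramethyl-4,6-dioxocyclohex-1-en-1-yl)-2-methylpropyl]-4,6-bis(trimethylsilyloxy)phenyl}-2-methylpropan-1-one, via bridged lactone 16 (not isolated)
Conditions: toluene (about 1 M), 100 °C, sealed tube, argon; volatiles and excess 15 removed under high vacuum
Reagents that add atoms: none
Why: The pyranone reacts as a cyclic 1,1,3-trioxygenated diene (C3=C4–C5=C6) in a normal-demand, probably asynchronous [4+2] addition to the ynone: C3, the terminus made nucleophilic by both silyloxy groups, bonds to the methoxy-bearing β-carbon and the ketene-acetal carbon C6 bonds to the acyl-bearing α-carbon, giving the 2-oxabicyclo[2.2.2]octadienone 16, which expels CO2 by retro-[4+2] at the same temperature. The closest known reactions are the Diels–Alder/decarboxylation benzannulation of 2-pyranones with alkynes and the regioselective benzannulation of open-chain 1-alkoxy-1,3-bis(silyloxy)dienes with acetylenic ketones; full substitution of both partners makes this the most demanding case of that reaction. Ring A is closed by this intermolecular [4+2] addition (bonds C2–C3 and C1–C6 of ring A) and made aromatic irreversibly by the CO2 extrusion. No stereocentre is created: the bridgeheads of 16 vanish on aromatisation, and the two arm centres are spectators that cannot ionise because every oxygen is capped and the medium is neutral. The only selectivity needed is regiochemical and is secured by the matched polarisation of diene and ynone; the methyl ynol ether cannot fragment to an acylketene during heating, and crowding at C3 is the rate risk.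

Step 7
Reactants: 17 capped arene
Product: 18 myrtucommulone A, 1-{2,4,6-trihydroxy-3,5-bis[(1R)-1-(2-hydroxy-3,3,5,5-tetramethyl-4,6-dioxocyclohex-1-en-1-yl)-2-methylpropyl]phenyl}-2-methylpropan-1-one
Conditions: BCl3 (1 M in CH2Cl2, 8 equiv), CH2Cl2, −78 → 0 °C; then pH 7 phosphate buffer, 0 °C; chromatography (removes any meso diastereomer)
Reagents that add atoms: none
Why: Boron trichloride cleaves, by chloride attack on methyl, the ethers whose oxygen is activated through a carbonyl (the aryl methyl ether ortho to the ketone through a six-membered boron chelate, the two vinylogous methyl esters through their enone carbonyl) and exchanges the aryl silyl ethers for borates, all at or below 0 °C, where boron-bound phenols should be too weakly nucleophilic to cyclise onto the syncarpyl rings and the benzylic C–C bonds should not ionise; buffered hydrolysis then releases 18 with both R centres unchanged.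

**Compound list**

1 | syncarpic acid, 2,2,4,4-tetramethylcyclohexane-1,3,5-trione | CC1(C)C(=O)CC(=O)C(C)(C)C1=O | starting material
2 | isobutyraldehyde, 2-methylpropanal | CC(C)C=O | starting material
3 | Mannich base, 5-hydroxy-2,2,6,6-tetramethyl-4-[2-methyl-1-(piperidin-1-yl)propyl]cyclohex-4-ene-1,3-dione (racemic) | CC(C)C(N1CCCCC1)C1=C(O)C(C)(C)C(=O)C(C)(C)C1=O | intermediate (not isolated)
4 | isobutylidenesyncarpic acid, 2,2,4,4-tetramethyl-6-(2-methylpropylidene)cyclohexane-1,3,5-trione | CC(C)C=C1C(=O)C(C)(C)C(=O)C(C)(C)C1=O | intermediate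
5 | dibenzyl 3-oxopentanedioate | O=C(CC(=O)OCc1ccccc1)CC(=O)OCc1ccccc1 | starting material
6 | mono-adduct, dibenzyl 2-[(1R)-1-(2-hydroxy-3,3,5,5-tetramethyl-4,6-dioxocyclohex-1-en-1-yl)-2-methylpropyl]-3-oxopentanedioate (C2 epimers) | O=C(CC(=O)OCc1ccccc1)C([C@H](C1=C(O)C(C)(C)C(=O)C(C)(C)C1=O)C(C)C)C(=O)OCc1ccccc1 | intermediate (not isolated)
7 | uncapped bis-adduct, dibenzyl 2,4-bis[(1R)-1-(2-hydroxy-3,3,5,5-tetramethyl-4,6-dioxocyclohex-1-en-1-yl)-2-methylpropyl]-3-oxopentanedioate (C2/C4 epimers, keto form drawn) | O=C(C([C@H](C1=C(O)C(C)(C)C(=O)C(C)(C)C1=O)C(C)C)C(=O)OCc1ccccc1)C([C@H](C1=C(O)C(C)(C)C(=O)C(C)(C)C1=O)C(C)C)C(=O)OCc1ccccc1 | intermediate (not isolated)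
8 | dibenzyl 2,4-bis[(1R)-1-(2-methoxy-3,3,5,5-tetramethyl-4,6-dioxocyclohex-1-en-1-yl)-2-methylpropyl]-3-oxopentanedioate (C2/C4 epimers) | O=C(C([C@H](C1=C(OC)C(C)(C)C(=O)C(C)(C)C1=O)C(C)C)C(=O)OCc1ccccc1)C([C@H](C1=C(OC)C(C)(C)C(=O)C(C)(C)C1=O)C(C)C)C(=O)OCc1ccccc1 | intermediate
9 | keto diacid, 2,4-bis[(1R)-1-(2-methoxy-3,3,5,5-tetramethyl-4,6-dioxocyclohex-1-en-1-yl)-2-methylpropyl]-3-oxopentanedioic acid (C2/C4 epimers) | O=C(C([C@H](C1=C(OC)C(C)(C)C(=O)C(C)(C)C1=O)C(C)C)C(=O)O)C([C@H](C1=C(OC)C(C)(C)C(=O)C(C)(C)C1=O)C(C)C)C(=O)O | intermediate (not isolated)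
10 | enolised cyclic anhydride, 4,6-dihydroxy-3,5-bis[(1S)-1-(2-methoxy-3,3,5,5-tetramethyl-4,6-dioxocyclohex-1-en-1-yl)-2-methylpropyl]-2H-pyran-2-one (dienol tautomer drawn) | O=C1OC(O)=C([C@H](C2=C(OC)C(C)(C)C(=O)C(C)(C)C2=O)C(C)C)C(O)=C1[C@H](C2=C(OC)C(C)(C)C(=O)C(C)(C)C2=O)C(C)C | intermediate
11 | 3,5-bis[(1S)-1-(2-methoxy-3,3,5,5-tetramethyl-4,6-dioxocyclohex-1-en-1-yl)-2-methylpropyl]-4,6-bis(trimethylsilyloxy)-2H-pyran-2-one | O=C1OC(O[Si](C)(C)C)=C([C@H](C2=C(OC)C(C)(C)C(=O)C(C)(C)C2=O)C(C)C)C(O[Si](C)(C)C)=C1[C@H](C2=C(OC)C(C)(C)C(=O)C(C)(C)C2=O)C(C)C | intermediate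
12 | 2-chloro-1,1-dimethoxyethane | COC(CCl)OC | starting material
13 | N-methoxy-N,2-dimethylpropanamide | CC(C)C(=O)N(C)OC | starting material
14 | lithium methoxyacetylide | [Li]C#COC | intermediate (not isolated)
15 | 1-methoxy-4-methylpent-1-yn-3-one | COC#CC(=O)C(C)C | intermediate
16 | bridged lactone, 8-methoxy-7-(2-methylpropanoyl)-4,6-bis[(1S)-1-(2-methoxy-3,3,5,5-tetramethyl-4,6-dioxocyclohex-1-en-1-yl)-2-methylpropyl]-1,5-bis(trimethylsilyloxy)-2-oxabicyclo[2.2.2]octa-5,7-dien-3-one (both bridgehead diastereomers) | O=C1OC2(O[Si](C)(C)C)C(C(=O)C(C)C)=C(OC)C1([C@H](C3=C(OC)C(C)(C)C(=O)C(C)(C)C3=O)C(C)C)C(O[Si](C)(C)C)=C2[C@H](C3=C(OC)C(C)(C)C(=O)C(C)(C)C3=O)C(C)C | intermediate (not isolated)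
17 | 1-{2-methoxy-3,5-bis[(1R)-1-(2-methoxy-3,3,5,5-tetramethyl-4,6-dioxocyclohex-1-en-1-yl)-2-methylpropyl]-4,6-bis(trimethylsilyloxy)phenyl}-2-methylpropan-1-one | CC(C)C(=O)c1c(OC)c([C@H](C2=C(OC)C(C)(C)C(=O)C(C)(C)C2=O)C(C)C)c(O[Si](C)(C)C)c([C@H](C2=C(OC)C(C)(C)C(=O)C(C)(C)C2=O)C(C)C)c1O[Si](C)(C)C | intermediate
18 | myrtucommulone A, (R,R) | CC(C)C(=O)c1c(O)c([C@H](C2=C(O)C(C)(C)C(=O)C(C)(C)C2=O)C(C)C)c(O)c([C@H](C2=C(O)C(C)(C)C(=O)C(C)(C)C2=O)C(C)C)c1O | target

**Step count and risks**

Total steps: 7. Longest linear sequence: 6 (steps 1, 2, 3, 4, 6, 7); step 5 is a one-step side branch.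

Steps most likely to fail:

Step 6. The cycloaddition may stall because the diene terminus C3 and the ynone are both fully substituted, so that silyl loss from the pyranone, oligomerisation of the ynone, or an open-chain conjugate adduct that does not close takes over. The fallback gives up the ring construction and uses the double Friedel–Crafts-type conjugate addition of an intact acylphloroglucinol. It sets out from 4 (2.1 equiv): 2-methyl-1-(2,4,6-trihydroxyphenyl)propan-1-one F1 is added in THF at 0 °C in the presence of LiAl[(R)-binaphtholate]2, or its enantiomer if that is the one that delivers R. The reaction passes through the mono-adduct 1-{2,4,6-trihydroxy-3-[(1R)-1-(2-hydroxy-3,3,5,5-tetramethyl-4,6-dioxocyclohex-1-en-1-yl)-2-methylpropyl]phenyl}-2-methylpropan-1-one F2 and arrives directly at 18; the meso diastereomer is removed by chromatography.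

Step 2. Turnover may fade as the acidic enol product accumulates and binds the amine of the catalyst. The second addition may show poor facial selectivity, so that the meso isomer builds up. Uncatalysed addition of the keto ester enol to the very electrophilic 4 may also erode selectivity. The fallback reverses the roles of donor and acceptor. It sets out from 5 and 2: Knoevenagel condensation (TiCl4, pyridine, THF, 0 °C) should give the bis-alkylidene dibenzyl 2,4-bis(2-methylpropylidene)-3-oxopentanedioate F3. Syncarpic acid 1 (2.1 equiv), whose acidity matches that of the product so the catalyst is not titrated, is then added twice under the same kind of amine–squaramide catalysis. This passes through the mono-adduct dibenzyl 2-[(1R)-1-(2-hydroxy-3,3,5,5-tetramethyl-4,6-dioxocyclohex-1-en-1-yl)-2-methylpropyl]-4-(2-methylpropylidene)-3-oxopentanedioate F4 and comes back to the route at 7, which is capped in the same flask to 8 as in step 2.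

Step 3. The β-keto diacid may lose CO2 before or during ring closure, or the hindered anhydride may close only partly and leave mixed acetic anhydrides. The fallback never handles the free acid and closes the ring through an acid chloride. It sets out from 8: hydrogenolysis as before, with the cold filtrate run directly into BSA, so that the acid is held as bis(trimethylsilyl) 2,4-bis[(1R)-1-(2-methoxy-3,3,5,5-tetramethyl-4,6-dioxocyclohex-1-en-1-yl)-2-methylpropyl]-3-oxopentanedioate F5. Oxalyl chloride (1 equiv) with catalytic DMF in CH2Cl2 at 0 °C turns one silyl ester into the acid chloride trimethylsilyl 5-chloro-2,4-bis[(1R)-1-(2-methoxy-3,3,5,5-tetramethyl-4,6-dioxocyclohex-1-en-1-yl)-2-methylpropyl]-3,5-dioxopentanoate F6, which acylates the neighbouring silyl carboxylate. In the silylating medium the ring-closed product is taken on to 11, where the route is rejoined.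

**Further compounds**

F1 | step 6 | 2-methyl-1-(2,4,6-trihydroxyphenyl)propan-1-one | CC(C)C(=O)c1c(O)cc(O)cc1O
F2 | step 6 | 1-{2,4,6-trihydroxy-3-[(1R)-1-(2-hydroxy-3,3,5,5-tetramethyl-4,6-dioxocyclohex-1-en-1-yl)-2-methylpropyl]phenyl}-2-methylpropan-1-one | CC(C)C(=O)c1c(O)cc(O)c([C@H](C2=C(O)C(C)(C)C(=O)C(C)(C)C2=O)C(C)C)c1O
F3 | step 2 | dibenzyl 2,4-bis(2-methylpropylidene)-3-oxopentanedioate | CC(C)C=C(C(=O)OCc1ccccc1)C(=O)C(=CC(C)C)C(=O)OCc1ccccc1
F4 | step 2 | dibenzyl 2-[(1R)-1-(2-hydroxy-3,3,5,5-tetramethyl-4,6-dioxocyclohex-1-en-1-yl)-2-methylpropyl]-4-(2-methylpropylidene)-3-oxopentanedioate | CC(C)C=C(C(=O)OCc1ccccc1)C(=O)C([C@H](C1=C(O)C(C)(C)C(=O)C(C)(C)C1=O)C(C)C)C(=O)OCc1ccccc1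
F5 | step 3 | bis(trimethylsilyl) 2,4-bis[(1R)-1-(2-methoxy-3,3,5,5-tetramethyl-4,6-dioxocyclohex-1-en-1-yl)-2-methylpropyl]-3-oxopentanedioate | O=C(C([C@H](C1=C(OC)C(C)(C)C(=O)C(C)(C)C1=O)C(C)C)C(=O)O[Si](C)(C)C)C([C@H](C1=C(OC)C(C)(C)C(=O)C(C)(C)C1=O)C(C)C)C(=O)O[Si](C)(C)C
F6 | step 3 | trimethylsilyl 5-chloro-2,4-bis[(1R)-1-(2-methoxy-3,3,5,5-tetramethyl-4,6-dioxocyclohex-1-en-1-yl)-2-methylpropyl]-3,5-dioxopentanoate | O=C(C([C@H](C1=C(OC)C(C)(C)C(=O)C(C)(C)C1=O)C(C)C)C(Cl)=O)C([C@H](C1=C(OC)C(C)(C)C(=O)C(C)(C)C1=O)C(C)C)C(=O)O[Si](C)(C)C
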